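**Strategy.** Ring A (the cyclohexane carrying the ester; eremophilane numbering C1–C5 and C10) is disconnected between the carbinol carbon C3 and the methyl-bearing carbon C4. The vicinal CH(O)–CH(CH3) pair beside quaternary C5 is treated as an aldehyde plus a vinyl group. Iron-hydride hydrogen-atom transfer to the vinyl group gives the secondary C4 radical, whose 6-exo addition to the aldehyde closes ring A, creates the secondary methyl, sets C3 and C4 and frees the hydroxyl for acylation. The precursor is a monocyclic (R)-4-methyl-4-vinylcyclohexenone with a 3-oxopropyl arm, made by a catalytic asymmetric Diels–Alder reaction. The diosphenol, isopropylidene and diester follow.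

Key step: step 8

Remarks and assumptions
- Eremophilane numbering is used in the explanations: C3 carbinol carbon, C4 CH(CH3), C5 quaternary carbon, C6–C10 ring B (C7 isopropylidene carbon, C8 ketone, C9 enol carbon, C10 sp2 ring-fusion carbon).
- The (S)-configured oxazaborolidinium catalyst is assumed to give the (1S)-aldehyde 6; if its facial sense on this diene is the opposite, the (R)-catalyst is used.
- Compounds 1 and 15 are assumed to be purchased.

Step 1
Reactants: 1 4-[(tert-butyldimethylsilyl)oxy]butanal; 2 1-(triphenyl-λ5-phosphanylidene)propan-2-one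
Product: 3 (3E)-7-[(tert-butyldimethylsilyl)oxy]hept-3-en-2-one
Conditions: CH2Cl2, 40 °C
Reagents that add atoms: none
Why: Wittig olefination with a stabilised acyl ylide, which reacts only with the aldehyde and should give the E-enone; no stereocentre is formed.

Step 2
Reactants: 3 (3E)-7-[(tert-butyldimethylsilyl)oxy]hept-3-en-2-one
Product: 4 (3E)-2,7-bis[(tert-butyldimethylsilyl)oxy]hepta-1,3-diene
Conditions: tert-butyldimethylsilyl triflate, Et3N, CH2Cl2, 0 °C
Reagents that add atoms: tert-butyldimethylsilyl triflate, CC(C)(C)[Si](C)(C)OS(=O)(=O)C(F)(F)F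
Why: Soft enolisation with O-silylation deprotonates the methyl group of the enone kinetically and gives the 2-silyloxy-1,3-diene with the E-alkene untouched.

Step 3
Reactants: 4 (3E)-2,7-bis[(tert-butyldimethylsilyl)oxy]hepta-1,3-diene; 5 methacrolein
Product: 6 (1S)-4-[(tert-butyldimethylsilyl)oxy]-2-{3-[(tert-butyldimethylsilyl)oxy]propyl}-1-methylcyclohex-3-ene-1-carbaldehyde (configuration at ring carbon 2 not controlled)
Conditions: (S)-3,3-diphenyl-1-(2-methylphenyl)tetrahydro-1H,3H-pyrrolo[1,2-c][1,3,2]oxazaborole (20 mol%), HNTf2 (17 mol%), CH2Cl2, −78 °C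
Reagents that add atoms: none
Why: Catalytic enantioselective Diels–Alder reaction under a chiral cationic oxazaborolidine Lewis acid: the 2-silyloxy and 4-alkyl groups of the diene both direct its unsubstituted terminus to the β-carbon of the enal, the catalyst-shielded face of bound methacrolein fixes the quaternary centre as S, and the endo/exo outcome at ring carbon 2 is irrelevant because that carbon becomes sp2 in step 5.

Step 4
Reactants: 6 (1S)-4-[(tert-butyldimethylsilyl)oxy]-2-{3-[(tert-butyldimethylsilyl)oxy]propyl}-1-methylcyclohex-3-ene-1-carbaldehyde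
Product: 7 (4R)-1-[(tert-butyldimethylsilyl)oxy]-3-{3-[(tert-butyldimethylsilyl)oxy]propyl}-4-ethenyl-4-methylcyclohex-1-ene (configuration at ring carbon 3 not controlled)
Conditions: methyltriphenylphosphonium bromide, KN(SiMe3)2, THF, 0 °C
Reagents that add atoms: methyltriphenylphosphonium bromide, C[P+](c1ccccc1)(c1ccccc1)c1ccccc1.[Br-]
Why: Wittig methylenation of a non-enolisable neopentyl aldehyde; the silyl enol ether and silyl ether are inert to the ylide and the quaternary centre cannot epimerise.

Step 5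
Reactants: 7 (4R)-1-[(tert-butyldimethylsilyl)oxy]-3-{3-[(tert-butyldimethylsilyl)oxy]propyl}-4-ethenyl-4-methylcyclohex-1-ene
Product: 8 (4R)-3-{3-[(tert-butyldimethylsilyl)oxy]propyl}-4-ethenyl-4-methylcyclohex-2-en-1-one
Conditions: Pd(OAc)2 (1.1 equiv), MeCN, 25 °C
Reagents that add atoms: none
Why: Saegusa–Ito oxidation: the regiodefined silyl enol ether gives an enolate of divalent palladium whose only β-hydrogen is the ring C3–H, so β-hydride elimination should deliver the 3,4,4-trisubstituted enone and erase the uncontrolled stereocentre.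

Step 6
Reactants: 8 (4R)-3-{3-[(tert-butyldimethylsilyl)oxy]propyl}-4-ethenyl-4-methylcyclohex-2-en-1-one
Product: 9 (4R)-4-ethenyl-3-(3-hydroxypropyl)-4-methylcyclohex-2-en-1-one
Conditions: HF·pyridine, pyridine, THF, 0 °C
Reagents that add atoms: none
Why: Fluoride-mediated cleavage of the primary silyl ether under mildly acidic conditions, which leave the enone and vinyl group alone and avoid base-induced oxa-Michael closure.

Step 7
Reactants: 9 (4R)-4-ethenyl-3-(3-hydroxypropyl)-4-methylcyclohex-2-en-1-one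
Product: 10 3-[(6R)-6-ethenyl-6-methyl-3-oxocyclohex-1-en-1-yl]propanal
Conditions: Dess–Martin periodinane, CH2Cl2, 0 to 25 °C
Reagents that add atoms: none
Why: Dess–Martin oxidation of the primary alcohol to the aldehyde under neutral conditions without over-oxidation.

Step 8
Reactants: 10 3-[(6R)-6-ethenyl-6-methyl-3-oxocyclohex-1-en-1-yl]propanal
Product: 11 (4aR,5R,6R)-6-hydroxy-4a,5-dimethyl-4,4a,5,6,7,8-hexahydronaphthalen-2(3H)-one
Conditions: Fe(acac)3 (20 mol%), PhSiH3 (2.5 equiv), degassed EtOH, 60 °C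
Reagents that add atoms: none
Why: Fe(acac)3 and PhSiH3 in EtOH generate a trivalent iron hydride that transfers a hydrogen atom to the terminal vinyl carbon (Markovnikov), giving the secondary radical at C4 next to quaternary C5; this radical adds to the aldehyde carbon C3, and the alkoxyl radical is reduced by divalent iron and protonated by ethanol, returning trivalent iron. The closest known reaction type is the iron-catalysed, HAT-initiated reductive radical cyclisation of alkene-tethered ketones and aldehydes. Ring A is closed in the 6-exo-trig mode onto C=O, and no other ring is formed. Both new stereocentres should be set by a chair-like transition state built on the existing cyclohexenone: the C5–C6 bond must be equatorial on the forming ring, so the C5 methyl is axial, the methyl on the radical carbon takes the pseudo-equatorial position (cis to the C5 methyl) and the aldehyde oxygen the pseudo-equatorial position (trans to the new methyl); because addition to C=O is reversible, less stable alkoxyl radicals can reopen before reduction. The step needs hydrogen-atom transfer to the isolated vinyl group rather than the enone, and attack on the aldehyde rather than the ring ketone; the first is secured by the preference of the iron hydride for electron-neutral alkenes and the hindered, fully substituted β-carbon of the enone, the second because 5-exo attack on the ring ketone would give a strained bridged alkoxyl radical that reverts.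

Step 9
Reactants: 11 (4aR,5R,6R)-6-hydroxy-4a,5-dimethyl-4,4a,5,6,7,8-hexahydronaphthalen-2(3H)-one
Product: 12 (4aR,5R,6R)-1,8a-epoxy-6-hydroxy-4a,5-dimethyloctahydronaphthalen-2(1H)-one (epoxide oxygen syn to the 4a-methyl)
Conditions: 30% aq. H2O2, NaOH (cat.), MeOH, 0 °C
Reagents that add atoms: hydrogen peroxide, OO
Why: Weitz–Scheffer nucleophilic epoxidation of the only electron-poor alkene; either epoxide face is acceptable because both converge in step 13 (the face syn to the angular methyl is drawn by analogy with steroidal 4-en-3-ones).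

Step 10
Reactants: 12 (4aR,5R,6R)-1,8a-epoxy-6-hydroxy-4a,5-dimethyloctahydronaphthalen-2(1H)-one; 13 acetone
Product: 14 (4aR,5R,6R)-1,8a-epoxy-6-hydroxy-3-(2-hydroxypropan-2-yl)-4a,5-dimethyloctahydronaphthalen-2(1H)-one (configuration at ring carbon 3 not controlled)
Conditions: LiN(iPr)2 (2.2 equiv), THF, −78 °C; acetone, −78 °C; AcOH quench
Reagents that add atoms: none
Why: Directed aldol addition: the base first forms the alkoxide and then the kinetic enolate at the only CH2 α to the ketone (C7), which adds to acetone; the new ring stereocentre is left open because it becomes sp2 in step 13.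

Step 11
Reactants: 15 ethyl 2-[bis(2,2,2-trifluoroethoxy)phosphoryl]propanoate
Product: 17 2-[bis(2,2,2-trifluoroethoxy)phosphoryl]propanoic acid, via trimethylstannyl ester 16 (not isolated)
Conditions: Me3SnOH (3 equiv), 1,2-dichloroethane, 70 °C; aq. HCl work-up
Reagents that add atoms: trimethyltin hydroxide, C[Sn](C)(C)O
Why: Me3SnOH-mediated hydrolysis of a carboxylic ester under neutral conditions, chosen because the hydroxide-sensitive P–OCH2CF3 groups should survive it.

Step 12
Reactants: 14 (4aR,5R,6R)-1,8a-epoxy-6-hydroxy-3-(2-hydroxypropan-2-yl)-4a,5-dimethyloctahydronaphthalen-2(1H)-one; 17 2-[bis(2,2,2-trifluoroethoxy)phosphoryl]propanoic acid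
Product: 18 (4aR,5R,6R)-1,8a-epoxy-3-(2-hydroxypropan-2-yl)-4a,5-dimethyl-2-oxodecahydronaphthalen-6-yl 2-[bis(2,2,2-trifluoroethoxy)phosphoryl]propanoate (epimers at the phosphonate carbon)
Conditions: DCC, DMAP (cat.), CH2Cl2, 0 to 25 °C
Reagents that add atoms: none
Why: Steglich esterification acylates the equatorial secondary alcohol while the tertiary alcohol is unreactive; the phosphonate-bearing carbon is planarised in step 16.

Step 13
Reactants: 18 (4aR,5R,6R)-1,8a-epoxy-3-(2-hydroxypropan-2-yl)-4a,5-dimethyl-2-oxodecahydronaphthalen-6-yl 2-[bis(2,2,2-trifluoroethoxy)phosphoryl]propanoate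
Product: 20 (1R,2R,8aR)-5-hydroxy-1,8a-dimethyl-6-oxo-7-(propan-2-ylidene)-1,2,3,4,6,7,8,8a-octahydronaphthalen-2-yl 2-[bis(2,2,2-trifluoroethoxy)phosphoryl]propanoate, via isopropylidene epoxy ketone 19 (not isolated)
Conditions: H2SO4 (cat.), AcOH, 25 °C
Reagents that add atoms: none
Why: Two acid-catalysed events of known type in one flask, namely enol-mediated dehydration of the tertiary β-hydroxy ketone to the conjugated isopropylidene ketone and the epoxy ketone to diosphenol rearrangement (opening at the tertiary epoxide carbon C10, then loss of the C9 proton), with the enol fixed toward C10 because C7 carries no hydrogen; the order of the two events does not change the outcome.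

Step 14
Reactants: 21 angelic acid [(2Z)-2-methylbut-2-enoic acid]; 22 2-bromoethanol
Product: 23 2-hydroxyethyl (2Z)-2-methylbut-2-enoate
Conditions: KHCO3, DMF, 40 °C
Reagents that add atoms: none
Why: SN2 O-alkylation of the carboxylate, which involves no acyl activation and therefore should leave the Z double bond untouched.

Step 15
Reactants: 23 2-hydroxyethyl (2Z)-2-methylbut-2-enoate
Product: 24 2-oxoethyl (2Z)-2-methylbut-2-enoate
Conditions: Dess–Martin periodinane, CH2Cl2, 0 °C; used at once
Reagents that add atoms: none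
Why: Dess–Martin oxidation gives the α-acyloxy aldehyde under non-basic conditions that do not isomerise the angelate.

Step 16
Reactants: 20 (1R,2R,8aR)-5-hydroxy-1,8a-dimethyl-6-oxo-7-(propan-2-ylidene)-1,2,3,4,6,7,8,8a-octahydronaphthalen-2-yl 2-[bis(2,2,2-trifluoroethoxy)phosphoryl]propanoate; 24 2-oxoethyl (2Z)-2-methylbut-2-enoate
Product: 25 (1R,2R,8aR)-5-hydroxy-1,8a-dimethyl-6-oxo-7-(propan-2-ylidene)-1,2,3,4,6,7,8,8a-octahydronaphthalen-2-yl (2Z)-2-methyl-4-{[(2Z)-2-methylbut-2-enoyl]oxy}but-2-enoate (CNP0301409.1)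
Conditions: KN(SiMe3)2 (2.1 equiv), 18-crown-6, THF, −78 °C; then 24, −78 °C; AcOH quench
Reagents that add atoms: none
Why: Still–Gennari variant of the Horner–Wadsworth–Emmons reaction: the first equivalent of base is taken by the diosphenol, the second forms the bis(trifluoroethyl)phosphonate anion, whose fast, kinetically controlled elimination should give the Z-trisubstituted enoate while the preformed angelate is untouched at −78 °C.

Compound list
1 | 4-[(tert-butyldimethylsilyl)oxy]butanal | O=CCCCO[Si](C)(C)C(C)(C)C | starting material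
2 | 1-(triphenyl-λ5-phosphanylidene)propan-2-one | CC(=O)C=P(c1ccccc1)(c1ccccc1)c1ccccc1 | starting material
3 | (3E)-7-[(tert-butyldimethylsilyl)oxy]hept-3-en-2-one | CC(=O)/C=C/CCCO[Si](C)(C)C(C)(C)C | intermediate
4 | (3E)-2,7-bis[(tert-butyldimethylsilyl)oxy]hepta-1,3-diene | C=C(O[Si](C)(C)C(C)(C)C)/C=C/CCCO[Si](C)(C)C(C)(C)C | intermediate
5 | methacrolein | CC(=C)C=O | starting material
6 | (1S)-4-[(tert-butyldimethylsilyl)oxy]-2-{3-[(tert-butyldimethylsilyl)oxy]propyl}-1-methylcyclohex-3-ene-1-carbaldehyde (ring carbon 2 not controlled) | CC(C)(C)[Si](C)(C)OCCCC1C=C(O[Si](C)(C)C(C)(C)C)CC[C@]1(C)C=O | intermediate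
7 | (4R)-1-[(tert-butyldimethylsilyl)oxy]-3-{3-[(tert-butyldimethylsilyl)oxy]propyl}-4-ethenyl-4-methylcyclohex-1-ene (ring carbon 3 not controlled) | CC(C)(C)[Si](C)(C)OCCCC1C=C(O[Si](C)(C)C(C)(C)C)CC[C@]1(C)C=C | intermediate
8 | (4R)-3-{3-[(tert-butyldimethylsilyl)oxy]propyl}-4-ethenyl-4-methylcyclohex-2-en-1-one | CC(C)(C)[Si](C)(C)OCCCC1=CC(=O)CC[C@]1(C)C=C | intermediate
9 | (4R)-4-ethenyl-3-(3-hydroxypropyl)-4-methylcyclohex-2-en-1-one | OCCCC1=CC(=O)CC[C@]1(C)C=C | intermediate
10 | 3-[(6R)-6-ethenyl-6-methyl-3-oxocyclohex-1-en-1-yl]propanal | O=CCCC1=CC(=O)CC[C@]1(C)C=C | intermediate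
11 | (4aR,5R,6R)-6-hydroxy-4a,5-dimethyl-4,4a,5,6,7,8-hexahydronaphthalen-2(3H)-one | O[C@@H]1CCC2=CC(=O)CC[C@]2(C)[C@H]1C | intermediate
12 | (4aR,5R,6R)-1,8a-epoxy-6-hydroxy-4a,5-dimethyloctahydronaphthalen-2(1H)-one (epoxide oxygen syn to the 4a-methyl) | O[C@@H]1CC[C@@]24O[C@H]4C(=O)CC[C@]2(C)[C@H]1C | intermediate
13 | acetone | CC(C)=O | starting material
14 | (4aR,5R,6R)-1,8a-epoxy-6-hydroxy-3-(2-hydroxypropan-2-yl)-4a,5-dimethyloctahydronaphthalen-2(1H)-one (ring carbon 3 not controlled) | O[C@@H]1CC[C@@]24O[C@H]4C(=O)C(C(C)(C)O)C[C@]2(C)[C@H]1C | intermediate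
15 | ethyl 2-[bis(2,2,2-trifluoroethoxy)phosphoryl]propanoate (racemic) | CCOC(=O)C(C)P(=O)(OCC(F)(F)F)OCC(F)(F)F | starting material
16 | trimethylstannyl 2-[bis(2,2,2-trifluoroethoxy)phosphoryl]propanoate | C[Sn](C)(C)OC(=O)C(C)P(=O)(OCC(F)(F)F)OCC(F)(F)F | intermediate
17 | 2-[bis(2,2,2-trifluoroethoxy)phosphoryl]propanoic acid (racemic) | OC(=O)C(C)P(=O)(OCC(F)(F)F)OCC(F)(F)F | intermediate
18 | (4aR,5R,6R)-1,8a-epoxy-3-(2-hydroxypropan-2-yl)-4a,5-dimethyl-2-oxodecahydronaphthalen-6-yl 2-[bis(2,2,2-trifluoroethoxy)phosphoryl]propanoate | CC(C(=O)O[C@@H]1CC[C@@]24O[C@H]4C(=O)C(C(C)(C)O)C[C@]2(C)[C@H]1C)P(=O)(OCC(F)(F)F)OCC(F)(F)F | intermediate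
19 | (4aR,5R,6R)-1,8a-epoxy-4a,5-dimethyl-2-oxo-3-(propan-2-ylidene)decahydronaphthalen-6-yl 2-[bis(2,2,2-trifluoroethoxy)phosphoryl]propanoate | CC(C(=O)O[C@@H]1CC[C@@]24O[C@H]4C(=O)C(=C(C)C)C[C@]2(C)[C@H]1C)P(=O)(OCC(F)(F)F)OCC(F)(F)F | intermediate
20 | (1R,2R,8aR)-5-hydroxy-1,8a-dimethyl-6-oxo-7-(propan-2-ylidene)-1,2,3,4,6,7,8,8a-octahydronaphthalen-2-yl 2-[bis(2,2,2-trifluoroethoxy)phosphoryl]propanoate | CC(C(=O)O[C@@H]1CCC2=C(O)C(=O)C(=C(C)C)C[C@]2(C)[C@H]1C)P(=O)(OCC(F)(F)F)OCC(F)(F)F | intermediate
21 | angelic acid [(2Z)-2-methylbut-2-enoic acid] | C/C=C(/C)C(=O)O | starting material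
22 | 2-bromoethanol | OCCBr | starting material
23 | 2-hydroxyethyl (2Z)-2-methylbut-2-enoate | C/C=C(/C)C(=O)OCCO | intermediate
24 | 2-oxoethyl (2Z)-2-methylbut-2-enoate | C/C=C(/C)C(=O)OCC=O | intermediate
25 | (1R,2R,8aR)-5-hydroxy-1,8a-dimethyl-6-oxo-7-(propan-2-ylidene)-1,2,3,4,6,7,8,8a-octahydronaphthalen-2-yl (2Z)-2-methyl-4-{[(2Z)-2-methylbut-2-enoyl]oxy}but-2-enoate | C/C=C(/C)C(=O)OC/C=C(/C)C(=O)O[C@@H]1CCC2=C(O)C(=O)C(=C(C)C)C[C@]2(C)[C@H]1C | target

Total step count: 16. Longest linear sequence: 13 steps (steps 1–10, 12, 13 and 16).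

Steps most likely to fail

Step 8 (key step). The carbon radical may be reduced before it cyclises (net hydrogenation of the vinyl group), or the two faces of the prochiral radical may be poorly distinguished, giving the trans-dimethyl isomer.

Step 13. Dehydration and epoxide opening may run at mismatched rates, or the cation at the tertiary epoxide carbon may rearrange while the tertiary alcohol ionises. The fallback separates the two events and masks the diosphenol. It sets out from 12. H2SO4 (cat.) in AcOH performs only the epoxy ketone rearrangement and gives (4aR,5R,6R)-1,6-dihydroxy-4a,5-dimethyl-4,4a,5,6,7,8-hexahydronaphthalen-2(3H)-one F1. TBSCl/Et3N silylates only the acidic enol hydroxyl to give (4aR,5R,6R)-1-[(tert-butyldimethylsilyl)oxy]-6-hydroxy-4a,5-dimethyl-4,4a,5,6,7,8-hexahydronaphthalen-2(3H)-one F2. LiN(iPr)2 (2.2 equiv) and acetone give the aldol (4aR,5R,6R)-1-[(tert-butyldimethylsilyl)oxy]-6-hydroxy-3-(2-hydroxypropan-2-yl)-4a,5-dimethyl-4,4a,5,6,7,8-hexahydronaphthalen-2(3H)-one F3. Acid 17 with DCC/DMAP gives the 6-O-{2-[bis(2,2,2-trifluoroethoxy)phosphoryl]propanoyl} ester of F3, F4. TsOH·H2O in benzene at 60 °C followed by HF·pyridine dehydrates the aldol and removes the enol silyl group. The route is rejoined at 20.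

Step 16. The diosphenolate may interfere: aggregation of the dianion, loss of Z-selectivity, or degradation of the α-acyloxy aldehyde by the second equivalent of base. The fallback olefinates while the diosphenol is still masked as the epoxy ketone. It sets out from 18. KN(SiMe3)2 (1.0 equiv) and 18-crown-6 in THF at −78 °C, then aldehyde 24, give (4aR,5R,6R)-1,8a-epoxy-3-(2-hydroxypropan-2-yl)-4a,5-dimethyl-2-oxodecahydronaphthalen-6-yl (2Z)-2-methyl-4-{[(2Z)-2-methylbut-2-enoyl]oxy}but-2-enoate F5; the far less acidic tertiary alcohol stays protonated. H2SO4 (cat.) in AcOH at 25 °C then effects the dehydration and the diosphenol rearrangement. The route is rejoined at 25.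

Further compounds
F1 | step 13 | (4aR,5R,6R)-1,6-dihydroxy-4a,5-dimethyl-4,4a,5,6,7,8-hexahydronaphthalen-2(3H)-one | O[C@@H]1CCC2=C(O)C(=O)CC[C@]2(C)[C@H]1C
F2 | step 13 | (4aR,5R,6R)-1-[(tert-butyldimethylsilyl)oxy]-6-hydroxy-4a,5-dimethyl-4,4a,5,6,7,8-hexahydronaphthalen-2(3H)-one | O[C@@H]1CCC2=C(O[Si](C)(C)C(C)(C)C)C(=O)CC[C@]2(C)[C@H]1C
F3 | step 13 | (4aR,5R,6R)-1-[(tert-butyldimethylsilyl)oxy]-6-hydroxy-3-(2-hydroxypropan-2-yl)-4a,5-dimethyl-4,4a,5,6,7,8-hexahydronaphthalen-2(3H)-one | O[C@@H]1CCC2=C(O[Si](C)(C)C(C)(C)C)C(=O)C(C(C)(C)O)C[C@]2(C)[C@H]1C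
F4 | step 13 | 6-O-{2-[bis(2,2,2-trifluoroethoxy)phosphoryl]propanoyl} ester of F3 | CC(C(=O)O[C@@H]1CCC2=C(O[Si](C)(C)C(C)(C)C)C(=O)C(C(C)(C)O)C[C@]2(C)[C@H]1C)P(=O)(OCC(F)(F)F)OCC(F)(F)F
F5 | step 16 | (4aR,5R,6R)-1,8a-epoxy-3-(2-hydroxypropan-2-yl)-4a,5-dimethyl-2-oxodecahydronaphthalen-6-yl (2Z)-2-methyl-4-{[(2Z)-2-methylbut-2-enoyl]oxy}but-2-enoate | C/C=C(/C)C(=O)OC/C=C(/C)C(=O)O[C@@H]1CC[C@@]24O[C@H]4C(=O)C(C(C)(C)O)C[C@]2(C)[C@H]1C
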